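All runs are calculated on assumed constants, noise included.

The recipes differ in the equivalents of Q, while L stands at 0.14 M and the last reading comes at 6.0 h.

| setting | beta | delta | epsilon | cedar | larch | ash |
|---|---|---|---|---|---|---|
| L | 0.14 M | 0.14 M | 0.14 M | 0.14 M | 0.14 M | 0.14 M |
| Q | 1.3 equiv | 2 equiv | 3.1 equiv | 2.20 equiv | 4.40 equiv | 1.10 equiv |
| remark | run made earlier | run made earlier | run made earlier |  |  |  |
| time |  |  |  | 6.0 h | 6.0 h | 6.0 h |

- beta (time / h: L / %, Z / %): 0.500: 78.9, 9.5; 1.00: 61.5, 17.9; 2.50: 35.1, 33.4; 6.00: 15.5, 47.1
- delta (time / h: L / %, Z / %): 1.50: 34.5, 32.6; 3.00: 18.5, 45.2; 5.00: 8.1, 51.7; 6.00: 7.9, 51.0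
- epsilon (time / h: L / %, Z / %): 0.500: 58.3, 21.7; 1.00: 32.5, 33.2; 2.50: 8.9, 49.5; 6.00: 4.0, 56.6

(scatter of a reading: 1 percentage point)

* part of the L that has reacted at the end, cedar
* part of the L that has reacted at the end, larch
* part of the L that has reacted at the end, ash
* what raising the equivalents of Q from its lowest to its highest value here does to the part of the L that has reacted (changes below 5 percentage points count as none) (it falls / it rises / no change)

- what has gone from L into another species counts as reacted, even if it can come back

L and Z don't add up to the charge: in the delta run at 6.00 h they come to 58.9 %, so something unseen holds the rest, and reacted L can't be read as Z. But L in the delta run goes from 8.1 % to 7.9 % over the last two readings, so a balance may be near.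

So I try a mass-action product, which I call the holding product: at the last reading, the fraction of L left times the free Q in equivalents of L. I take free Q as the charge minus Z, assuming each Z costs one Q. Beta gives 0.128, delta 0.118 and epsilon 0.101. They drift, but epsilon's L is 4.0 % with a scatter of 1 percentage point, so I carry the mean, 0.116.

Ash, at 1.10 equiv, is the hard flask: L left needs free Q, free Q needs Z, and Z needs L. Beta's Z gives free Q 0.629, so L is 18.4 %. Putting that back with beta's share of Z in reacted L gives Z 0.455 and L 18.0 %, so I say 82.0 % reacted in ash.

The forecast, noting “Q is nearly stoichiometric”, gives ash 77 % (73.5 % to 80.5 %), which is less than mine, cedar 93.2 % and larch 97.6 %. Its answer on the trend is "it rises".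

The flask gives 93.3 % for cedar, 96.0 % for larch and 81.7 % for ash, and on the trend "it rises", by 14 points.

    L + Q ⇌ Z + X (K = 1.50, k = 1.40 M⁻¹ h⁻¹)
    L + X ⇌ J, settled at all times (K = 330 M⁻¹)
    D ⇌ X, rate k3*(cs3 - [X]) while solid is left; crystals form when [X] > cs3 (solubility = 23.0 mM, k = 1.10 h⁻¹)

Ash ends with a smaller share of its L left, 18 %, than of its Q, 61 %, which makes a holding product of 0.121 beside the carried 0.116. A neighbour of cedar charged with 0.550 equiv of Q ends with Z at 29.0 %, so its free Q is 0.260, and the carried product gives L 44.6 %. That neighbour's L stands at 43 %.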